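**Retrosynthetic overview**
1. Target ⇐ C5 chloride introduced last, with inversion, by chloride opening of a 5,6-acetoxonium ion on the (3Z)-enyne 5,6-diol; the enyne comes from a C4 aldehyde by Peterson olefination; C12–Br comes from a C12 alcohol with inversion; the C13 ethyl is a reduced vinyl group.
2. The oxocene, the only ring of the target, is closed by forming C12–C13: a (Z)-γ-alkoxyallylboronate carried on O7 adds intramolecularly to a C12 aldehyde, which also sets C12 and C13.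
3. Enabling feature: the vicinal C12(Br)/C13(O-ring) pair beside the ring oxygen is the retron of an aldehyde + γ-alkoxyallyl–boron addition, and the ring olefin C9=C10(Cl), whose ring carbons C8 and C11 are cis, holds O7 and C12 within reach for eight-membered closure.
4. Acyclic precursor: C9=C10(Cl) by syn-hydrostannation/chlorodestannylation of a C9≡C10 ynoate (ester carbon = C11); C12 by dithiane alkylation; C13–C15 from an O-allyl group by cross-metathesis with vinyl-Bpin and olefin transposition.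
5. C5, C6 and C7 come from D-glucal; its pyranose ring is opened by alkyne homologation of the 2-deoxy lactol, so only a temporary 4,6-silylene ring precedes the oxocene.

Key step: step 16

Remark: locants C1–C15 in the explanations are those of the target chain (C1 = terminal alkyne carbon, ring oxygen between C7 and C13); systematic names carry their own locants and CIP descriptors; TBS = tert-butyldimethylsilyl, TIPS = triisopropylsilyl, Bpin = 4,4,5,5-tetramethyl-1,3,2-dioxaborolan-2-yl; D-glucal and all reagents named are taken as commercially available.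

**Route**

Step 1
Reactants: 1 D-glucal
Product: 2 4,6-O-(di-tert-butylsilanediyl)-D-glucal
Conditions: tBu2Si(OTf)2, pyridine, DMF, –40 °C
Reagents that add atoms: di-tert-butylsilyl bis(trifluoromethanesulfonate), CC(C)(C)[Si](OS(=O)(=O)C(F)(F)F)(OS(=O)(=O)C(F)(F)F)C(C)(C)C
Why: Cyclic silylene protection bridges the 1,3-related O4/O6 diol as a six-membered ring and should leave only the allylic 3-OH (the future ring oxygen O7) free.

Step 2
Reactants: 2 4,6-O-(di-tert-butylsilanediyl)-D-glucal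
Product: 4 3-O-allyl-4,6-O-(di-tert-butylsilanediyl)-D-glucal, via sodium alkoxide 3 (not isolated)
Conditions: NaH, allyl bromide, DMF, 0 °C → rt
Reagents that add atoms: allyl bromide, C=CCBr
Why: Williamson etherification of the only free hydroxyl puts the future C13/C14 carbons on O7 without touching a stereocentre.

Step 3
Reactants: 4 3-O-allyl-4,6-O-(di-tert-butylsilanediyl)-D-glucal
Product: 5 3-O-allyl-2-deoxy-4,6-O-(di-tert-butylsilanediyl)-D-arabino-hexopyranose (anomer mixture)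
Conditions: Ph3P·HBr (cat.), H2O, THF, rt
Reagents that add atoms: water, O
Why: Ph3P·HBr-catalysed Markovnikov hydration of the glycal enol ether (proton to C8, water to C9) should give the 2-deoxy lactol without Ferrier-type loss of the 3-O-allyl group.

Step 4
Reactants: 5 3-O-allyl-2-deoxy-4,6-O-(di-tert-butylsilanediyl)-D-arabino-hexopyranose
Product: 7 (4R,5R)-4-[(1R)-1-(allyloxy)but-3-yn-1-yl]-2,2-di-tert-butyl-1,3,2-dioxasilinan-5-ol, via open-chain aldehyde 6 (not isolated)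
Conditions: MeC(O)C(N2)P(O)(OMe)2, K2CO3, MeOH, rt
Reagents that add atoms: dimethyl (1-diazo-2-oxopropyl)phosphonate (Ohira–Bestmann reagent), CC(=O)C(=[N+]=[N-])P(=O)(OC)OC
Why: Seyferth–Gilbert homologation with the Ohira–Bestmann reagent converts the lactol-masked C9 aldehyde into the terminal alkyne (adding C10) and releases the former ring oxygen as the free C5 hydroxyl.

Step 5
Reactants: 7 (4R,5R)-4-[(1R)-1-(allyloxy)but-3-yn-1-yl]-2,2-di-tert-butyl-1,3,2-dioxasilinan-5-ol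
Product: 8 (2R,3R,4R)-4-(allyloxy)hept-6-yne-1,2,3-triol
Conditions: HF·pyridine, THF, 0 °C → rt
Reagents that add atoms: none
Why: Fluoride-induced desilylation cleaves both Si–O bonds of the silylene and should give the C4/C5/C6 triol with alkyne and allyl ether intact.

Step 6
Reactants: 8 (2R,3R,4R)-4-(allyloxy)hept-6-yne-1,2,3-triol
Product: 9 (2R,3S,4R)-4-(allyloxy)-1,2,3-tris(TBS-oxy)hept-6-yne
Conditions: TBSOTf, 2,6-lutidine, CH2Cl2, –78 → 0 °C
Reagents that add atoms: tert-butyldimethylsilyl trifluoromethanesulfonate, CC(C)(C)[Si](C)(C)OS(=O)(=O)C(F)(F)F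
Why: Exhaustive silylation with the silyl triflate protects one primary and two secondary hydroxyls as TBS ethers, which are later told apart by their rate of cleavage.

Step 7
Reactants: 9 (2R,3S,4R)-4-(allyloxy)-1,2,3-tris(TBS-oxy)hept-6-yne
Product: 11 methyl (5R,6S,7R)-5-(allyloxy)-6,7,8-tris(TBS-oxy)oct-2-ynoate, via lithium acetylide 10 (not isolated)
Conditions: n-BuLi, THF, –78 °C; then ClCO2Me
Reagents that add atoms: methyl chloroformate, COC(=O)Cl
Why: Deprotonation of the terminal alkyne and C-acylation of the lithium acetylide should give the ynoate whose ester carbon becomes C11.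

Step 8
Reactants: 11 methyl (5R,6S,7R)-5-(allyloxy)-6,7,8-tris(TBS-oxy)oct-2-ynoate
Product: 12 methyl (2E,5R,6S,7R)-5-(allyloxy)-6,7,8-tris(TBS-oxy)-2-(tributylstannyl)oct-2-enoate
Conditions: Bu3SnH, Pd(PPh3)4 (cat.), THF, 0 °C
Reagents that add atoms: tributyltin hydride, CCCC[SnH](CCCC)CCCC
Why: Pd-catalysed hydrostannation of an alkynoate is a syn addition that puts tin on the α-carbon (C10) and hydrogen on C9, so C8 and the ester carbon C11 end up cis on the new olefin, and the isolated allyl ether should not react.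

Step 9
Reactants: 12 methyl (2E,5R,6S,7R)-5-(allyloxy)-6,7,8-tris(TBS-oxy)-2-(tributylstannyl)oct-2-enoate
Product: 13 methyl (2E,5R,6S,7R)-5-(allyloxy)-2-chloro-6,7,8-tris(TBS-oxy)oct-2-enoate
Conditions: CuCl2, THF, rt
Reagents that add atoms: copper dichloride, [Cu+2].[Cl-].[Cl-]
Why: Chlorodestannylation of an alkenylstannane with CuCl2 proceeds with retention of olefin geometry and should give the chloroalkene with C8 and C11 cis, as the oxocene needs.

Step 10
Reactants: 13 methyl (2E,5R,6S,7R)-5-(allyloxy)-2-chloro-6,7,8-tris(TBS-oxy)oct-2-enoate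
Product: 14 (2E,5R,6S,7R)-5-(allyloxy)-2-chloro-6,7,8-tris(TBS-oxy)oct-2-en-1-ol
Conditions: iBu2AlH, CH2Cl2, –78 °C
Reagents that add atoms: none
Why: 1,2-Reduction of the enoate with the aluminium hydride should give the primary allylic alcohol (C11) without touching the vinyl chloride or the silyl ethers.

Step 11
Reactants: 14 (2E,5R,6S,7R)-5-(allyloxy)-2-chloro-6,7,8-tris(TBS-oxy)oct-2-en-1-ol
Product: 15 (2E,5R,6S,7R)-5-(allyloxy)-1-bromo-2-chloro-6,7,8-tris(TBS-oxy)oct-2-ene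
Conditions: CBr4, PPh3, CH2Cl2, 0 °C
Reagents that add atoms: carbon tetrabromide, BrC(Br)(Br)Br
Why: The Appel reaction converts the primary allylic alcohol into the bromide by SN2 at C11 without changing the olefin geometry.

Step 12
Reactants: 15 (2E,5R,6S,7R)-5-(allyloxy)-1-bromo-2-chloro-6,7,8-tris(TBS-oxy)oct-2-ene
Product: 16 2-[(2E,5R,6S,7R)-5-(allyloxy)-2-chloro-6,7,8-tris(TBS-oxy)oct-2-en-1-yl]-1,3-dithiane
Conditions: 1,3-dithiane, n-BuLi, THF, –30 °C; then 15, –78 °C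
Reagents that add atoms: 1,3-dithiane, C1CSCSC1
Why: Corey–Seebach alkylation: 2-lithio-1,3-dithiane should displace the primary allylic bromide by SN2 and bring in C12 at the aldehyde oxidation level.

Step 13
Reactants: 16 2-[(2E,5R,6S,7R)-5-(allyloxy)-2-chloro-6,7,8-tris(TBS-oxy)oct-2-en-1-yl]-1,3-dithiane
Product: 17 (3E,6R,7S,8R)-6-(allyloxy)-3-chloro-1,1-dimethoxy-7,8,9-tris(TBS-oxy)non-3-ene
Conditions: PhI(OCOCF3)2, MeOH, 0 °C
Reagents that add atoms: methanol, CO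
Why: Oxidative dithiane cleavage by the hypervalent iodine reagent in methanol gives the dimethyl acetal directly, so the isomerisation-prone β,γ-unsaturated aldehyde is never set free at this stage.

Step 14
Reactants: 17 (3E,6R,7S,8R)-6-(allyloxy)-3-chloro-1,1-dimethoxy-7,8,9-tris(TBS-oxy)non-3-ene
Product: 18 (3E,6R,7S,8R)-3-chloro-1,1-dimethoxy-6-{[(2E)-3-(Bpin)prop-2-en-1-yl]oxy}-7,8,9-tris(TBS-oxy)non-3-ene
Conditions: vinyl-Bpin, second-generation Grubbs catalyst RuCl2(=CHPh)(H2IMes)(PCy3) (cat.), CH2Cl2, 40 °C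
Reagents that add atoms: vinylboronic acid pinacol ester, C=CB1OC(C)(C)C(C)(C)O1
Why: Olefin cross-metathesis of the terminal allyl ether with the vinylboronate should give the (E)-alkenylboronate (which supplies C15), while the trisubstituted chloroalkene is inert to the ruthenium carbene.

Step 15
Reactants: 18 (3E,6R,7S,8R)-3-chloro-1,1-dimethoxy-6-{[(2E)-3-(Bpin)prop-2-en-1-yl]oxy}-7,8,9-tris(TBS-oxy)non-3-ene
Product: 19 (3E,6R,7S,8R)-3-chloro-1,1-dimethoxy-6-{[(1Z)-3-(Bpin)prop-1-en-1-yl]oxy}-7,8,9-tris(TBS-oxy)non-3-ene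
Conditions: NiCl2(dppb) (cat., dppb = Ph2P(CH2)4PPh2), LiBHEt3 (cat.), THF, rt
Reagents that add atoms: none
Why: Nickel-hydride-catalysed olefin transposition (1,3-hydrogen shift) moves the double bond into conjugation with the ether oxygen and, as in the nickel-catalysed isomerisation of allyl ethers to (Z)-enol ethers, should give the (Z)-γ-alkoxyallylboronate.

Step 16
Reactants: 19 (3E,6R,7S,8R)-3-chloro-1,1-dimethoxy-6-{[(1Z)-3-(Bpin)prop-1-en-1-yl]oxy}-7,8,9-tris(TBS-oxy)non-3-ene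
Product: 22 (2R,3R,5E,8R)-5-chloro-2-ethenyl-8-[(1S,2R)-1,2,3-tris(TBS-oxy)propyl]-3,4,7,8-tetrahydro-2H-oxocin-3-ol, via aldehyde 20 (not isolated), via borate ester 21 (not isolated)
Conditions: Yb(OTf)3, MeCN/H2O, rt, high dilution
Reagents that add atoms: water, O
Why: Yb(OTf)3 in wet acetonitrile should hydrolyse only the dimethyl acetal, and the liberated C12 aldehyde 20 is then attacked by the γ-carbon (C13) of the pinacol (Z)-γ-alkoxyallylboronate through a closed, boron–carbonyl-coordinated six-membered chair (Zimmerman–Traxler-type) transition state, which forms C12–C13 and the borate 21 that is hydrolysed on work-up. The closest known reaction type is the intramolecular allylboration of ω-formyl γ-alkoxyallylboronates, established for 2-vinyl-3-hydroxy tetrahydropyrans, oxepanes and cis-olefin-containing oxocenes. The oxocene closes in an 8-exo-trig mode (both the C=O and the transposing C=C lie outside the new ring), which is feasible because the ring olefin C9=C10(Cl) holds C8 and C11 cis and so removes much of the entropic cost. C12 and C13 are set together by the enol ether geometry: the Z configuration places the ring oxygen axial and the C11 chain equatorial in the chair, which translates into the cis relationship of C12–OH and C13–vinyl. C13 relative to C7 is controlled by the existing C7 centre: with the C7–H bond eclipsing the enol ether plane (minimised allylic 1,3-strain) the C8 tether can deliver the aldehyde only to the enol ether face opposite the bulky C4–C6 chain, which should give the 2,8-cis oxocene. The step needs chemoselective acetal hydrolysis without protodeboronation of the acid-sensitive enol ether or loss of TBS groups, secured by the mild lanthanide triflate, and intramolecular over intermolecular allylation, secured by the cis-olefin tether and high dilution.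

Step 17
Reactants: 22 (2R,3R,5E,8R)-5-chloro-2-ethenyl-8-[(1S,2R)-1,2,3-tris(TBS-oxy)propyl]-3,4,7,8-tetrahydro-2H-oxocin-3-ol
Product: 23 (2R,3R,5E,8R)-5-chloro-2-ethyl-8-[(1S,2R)-1,2,3-tris(TBS-oxy)propyl]-3,4,7,8-tetrahydro-2H-oxocin-3-ol
Conditions: 2-O2NC6H4SO2NHNH2, Et3N, CH2Cl2, rt
Reagents that add atoms: none
Why: Diimide reduction saturates the monosubstituted vinyl group much faster than the trisubstituted chloroalkene and cannot hydrogenolyse the C–Cl bond, giving the C13 ethyl group.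

Step 18
Reactants: 23 (2R,3R,5E,8R)-5-chloro-2-ethyl-8-[(1S,2R)-1,2,3-tris(TBS-oxy)propyl]-3,4,7,8-tetrahydro-2H-oxocin-3-ol
Product: 24 (2R,3S,5E,8R)-3-bromo-5-chloro-2-ethyl-8-[(1S,2R)-1,2,3-tris(TBS-oxy)propyl]-3,4,7,8-tetrahydro-2H-oxocine
Conditions: CBr4, P(n-Oct)3, toluene, 70 °C
Reagents that add atoms: carbon tetrabromide, BrC(Br)(Br)Br
Why: Appel-type bromination displaces the activated C12 oxygen by bromide in an SN2 step with inversion, turning the hydroxyl cis to the C13 ethyl into the (12S)-bromide trans to it.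

Step 19
Reactants: 24 (2R,3S,5E,8R)-3-bromo-5-chloro-2-ethyl-8-[(1S,2R)-1,2,3-tris(TBS-oxy)propyl]-3,4,7,8-tetrahydro-2H-oxocine
Product: 25 (2R,3S)-3-[(2R,4E,7S,8R)-7-bromo-5-chloro-8-ethyl-3,6,7,8-tetrahydro-2H-oxocin-2-yl]-2,3-bis(TBS-oxy)propan-1-ol
Conditions: HF·pyridine, pyridine, THF, 0 °C
Reagents that add atoms: none
Why: Rate-selective desilylation: buffered HF·pyridine should cleave the unhindered primary TBS ether much faster than the two flanked secondary ones.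

Step 20
Reactants: 25 (2R,3S)-3-[(2R,4E,7S,8R)-7-bromo-5-chloro-8-ethyl-3,6,7,8-tetrahydro-2H-oxocin-2-yl]-2,3-bis(TBS-oxy)propan-1-ol
Product: 26 (2S,3S)-3-[(2R,4E,7S,8R)-7-bromo-5-chloro-8-ethyl-3,6,7,8-tetrahydro-2H-oxocin-2-yl]-2,3-bis(TBS-oxy)propanal
Conditions: Dess–Martin periodinane, CH2Cl2, rt
Reagents that add atoms: none
Why: Dess–Martin oxidation gives the α-silyloxy aldehyde (C4) under non-basic conditions that should not epimerise C5 (the descriptor changes only through CIP priorities).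

Step 21
Reactants: 26 (2S,3S)-3-[(2R,4E,7S,8R)-7-bromo-5-chloro-8-ethyl-3,6,7,8-tetrahydro-2H-oxocin-2-yl]-2,3-bis(TBS-oxy)propanal
Product: 28 (2R,4E,7S,8R)-7-bromo-5-chloro-8-ethyl-2-[(1S,2R,3Z)-1,2-bis(TBS-oxy)-6-(triisopropylsilyl)hex-3-en-5-yn-1-yl]-3,6,7,8-tetrahydro-2H-oxocine, via lithium alkoxide 27 (not isolated)
Conditions: TIPSC≡CCH2TIPS, n-BuLi, THF, –78 °C; then 26, –78 °C → rt
Reagents that add atoms: 1,3-bis(triisopropylsilyl)propyne, CC(C)[Si](C(C)C)(C(C)C)CC#C[Si](C(C)C)(C(C)C)C(C)C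
Why: Peterson olefination: the lithiated bis-silylpropyne adds to the aldehyde and the β-silyl alkoxide undergoes stereospecific syn-elimination, the bulky TIPS groups steering the sequence to the (Z)-enyne (C1–C3 added).

Step 22
Reactants: 28 (2R,4E,7S,8R)-7-bromo-5-chloro-8-ethyl-2-[(1S,2R,3Z)-1,2-bis(TBS-oxy)-6-(triisopropylsilyl)hex-3-en-5-yn-1-yl]-3,6,7,8-tetrahydro-2H-oxocine
Product: 29 (1R,2R,3Z)-1-[(2R,4E,7S,8R)-7-bromo-5-chloro-8-ethyl-3,6,7,8-tetrahydro-2H-oxocin-2-yl]hex-3-en-5-yne-1,2-diol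
Conditions: Bu4NF, THF, 0 °C → rt
Reagents that add atoms: none
Why: Fluoride-mediated desilylation removes the alkynyl TIPS group and both secondary TBS ethers in one operation, exposing the anti-5,6-diol while no chlorohydrin is yet present to suffer from the basic fluoride.

Step 23
Reactants: 29 (1R,2R,3Z)-1-[(2R,4E,7S,8R)-7-bromo-5-chloro-8-ethyl-3,6,7,8-tetrahydro-2H-oxocin-2-yl]hex-3-en-5-yne-1,2-diol
Product: 31 (1S,2S,3Z)-1-[(2R,4E,7S,8R)-7-bromo-5-chloro-8-ethyl-3,6,7,8-tetrahydro-2H-oxocin-2-yl]-2-chlorohex-3-en-5-yn-1-yl acetate, via cyclic orthoacetate 30 (not isolated)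
Conditions: MeC(OMe)3, PPTS (cat.), CH2Cl2, rt; then Me3SiCl, CH2Cl2, 0 °C
Reagents that add atoms: trimethyl orthoacetate, CC(OC)(OC)OC; chlorotrimethylsilane, C[Si](C)(C)Cl
Why: Stereospecific diol-to-chlorohydrin-ester conversion: the cyclic orthoacetate is ionised by Me3SiCl to a 1,3-dioxolan-2-ylium ion that chloride opens by SN2 at the allylic carbon C5 (C6 is deactivated by the adjacent C7–O bond), with inversion, which sets (5S)-Cl and leaves O6 as the acetate.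

Step 24
Reactants: 31 (1S,2S,3Z)-1-[(2R,4E,7S,8R)-7-bromo-5-chloro-8-ethyl-3,6,7,8-tetrahydro-2H-oxocin-2-yl]-2-chlorohex-3-en-5-yn-1-yl acetate
Product: 32 (1S,2S,3Z)-1-[(2R,4E,7S,8R)-7-bromo-5-chloro-8-ethyl-3,6,7,8-tetrahydro-2H-oxocin-2-yl]-2-chlorohex-3-en-5-yn-1-ol
Conditions: iBu2AlH, CH2Cl2, –78 °C
Reagents that add atoms: none
Why: Reductive ester cleavage with the aluminium hydride at low temperature removes the acetate without generating a basic alkoxide that would close the chlorohydrin to an epoxide.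

**Compound list**
1 | D-glucal | OC[C@@H]1[C@@H](O)[C@H](O)C=CO1 | starting material
2 | 4,6-O-(di-tert-butylsilanediyl)-D-glucal | CC(C)(C)[Si]1(C(C)(C)C)OC[C@@H]2[C@@H](O1)[C@H](O)C=CO2 | intermediate
3 | sodium 3-alkoxide of 2 | CC(C)(C)[Si]1(C(C)(C)C)OC[C@@H]2[C@@H](O1)[C@H](O[Na])C=CO2 | intermediate
4 | 3-O-allyl-4,6-O-(di-tert-butylsilanediyl)-D-glucal | CC(C)(C)[Si]1(C(C)(C)C)OC[C@@H]2[C@@H](O1)[C@H](OCC=C)C=CO2 | intermediate
5 | 3-O-allyl-2-deoxy-4,6-O-(di-tert-butylsilanediyl)-D-arabino-hexopyranose (anomer mixture) | CC(C)(C)[Si]1(C(C)(C)C)OC[C@@H]2[C@@H](O1)[C@H](OCC=C)CC(O)O2 | intermediate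
6 | open-chain aldehyde form of 5 (C9 aldehyde, free 5-OH) | CC(C)(C)[Si]1(C(C)(C)C)OC[C@@H](O)[C@@H](O1)[C@H](OCC=C)CC=O | intermediate
7 | (4R,5R)-4-[(1R)-1-(allyloxy)but-3-yn-1-yl]-2,2-di-tert-butyl-1,3,2-dioxasilinan-5-ol | CC(C)(C)[Si]1(C(C)(C)C)OC[C@@H](O)[C@@H](O1)[C@H](OCC=C)CC#C | intermediate
8 | (2R,3R,4R)-4-(allyloxy)hept-6-yne-1,2,3-triol | OC[C@@H](O)[C@@H](O)[C@H](OCC=C)CC#C | intermediate
9 | (2R,3S,4R)-4-(allyloxy)-1,2,3-tris(TBS-oxy)hept-6-yne | CC(C)(C)[Si](C)(C)OC[C@@H](O[Si](C)(C)C(C)(C)C)[C@@H](O[Si](C)(C)C(C)(C)C)[C@H](OCC=C)CC#C | intermediate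
10 | lithium acetylide of 9 | CC(C)(C)[Si](C)(C)OC[C@@H](O[Si](C)(C)C(C)(C)C)[C@@H](O[Si](C)(C)C(C)(C)C)[C@H](OCC=C)CC#C[Li] | intermediate
11 | methyl (5R,6S,7R)-5-(allyloxy)-6,7,8-tris(TBS-oxy)oct-2-ynoate | CC(C)(C)[Si](C)(C)OC[C@@H](O[Si](C)(C)C(C)(C)C)[C@@H](O[Si](C)(C)C(C)(C)C)[C@H](OCC=C)CC#CC(=O)OC | intermediate
12 | methyl (2E,5R,6S,7R)-5-(allyloxy)-6,7,8-tris(TBS-oxy)-2-(tributylstannyl)oct-2-enoate | CC(C)(C)[Si](C)(C)OC[C@@H](O[Si](C)(C)C(C)(C)C)[C@@H](O[Si](C)(C)C(C)(C)C)[C@H](OCC=C)C/C=C(/[Sn](CCCC)(CCCC)CCCC)C(=O)OC | intermediate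
13 | methyl (2E,5R,6S,7R)-5-(allyloxy)-2-chloro-6,7,8-tris(TBS-oxy)oct-2-enoate | CC(C)(C)[Si](C)(C)OC[C@@H](O[Si](C)(C)C(C)(C)C)[C@@H](O[Si](C)(C)C(C)(C)C)[C@H](OCC=C)C/C=C(/Cl)C(=O)OC | intermediate
14 | (2E,5R,6S,7R)-5-(allyloxy)-2-chloro-6,7,8-tris(TBS-oxy)oct-2-en-1-ol | CC(C)(C)[Si](C)(C)OC[C@@H](O[Si](C)(C)C(C)(C)C)[C@@H](O[Si](C)(C)C(C)(C)C)[C@H](OCC=C)C/C=C(/Cl)CO | intermediate
15 | (2E,5R,6S,7R)-5-(allyloxy)-1-bromo-2-chloro-6,7,8-tris(TBS-oxy)oct-2-ene | CC(C)(C)[Si](C)(C)OC[C@@H](O[Si](C)(C)C(C)(C)C)[C@@H](O[Si](C)(C)C(C)(C)C)[C@H](OCC=C)C/C=C(/Cl)CBr | intermediate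
16 | 2-[(2E,5R,6S,7R)-5-(allyloxy)-2-chloro-6,7,8-tris(TBS-oxy)oct-2-en-1-yl]-1,3-dithiane | CC(C)(C)[Si](C)(C)OC[C@@H](O[Si](C)(C)C(C)(C)C)[C@@H](O[Si](C)(C)C(C)(C)C)[C@H](OCC=C)C/C=C(/Cl)CC1SCCCS1 | intermediate
17 | (3E,6R,7S,8R)-6-(allyloxy)-3-chloro-1,1-dimethoxy-7,8,9-tris(TBS-oxy)non-3-ene | CC(C)(C)[Si](C)(C)OC[C@@H](O[Si](C)(C)C(C)(C)C)[C@@H](O[Si](C)(C)C(C)(C)C)[C@H](OCC=C)C/C=C(/Cl)CC(OC)OC | intermediate
18 | (3E,6R,7S,8R)-3-chloro-1,1-dimethoxy-6-{[(2E)-3-(Bpin)prop-2-en-1-yl]oxy}-7,8,9-tris(TBS-oxy)non-3-ene | CC(C)(C)[Si](C)(C)OC[C@@H](O[Si](C)(C)C(C)(C)C)[C@@H](O[Si](C)(C)C(C)(C)C)[C@H](OC/C=C/B1OC(C)(C)C(C)(C)O1)C/C=C(/Cl)CC(OC)OC | intermediate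
19 | (3E,6R,7S,8R)-3-chloro-1,1-dimethoxy-6-{[(1Z)-3-(Bpin)prop-1-en-1-yl]oxy}-7,8,9-tris(TBS-oxy)non-3-ene | CC(C)(C)[Si](C)(C)OC[C@@H](O[Si](C)(C)C(C)(C)C)[C@@H](O[Si](C)(C)C(C)(C)C)[C@H](O/C=C\CB1OC(C)(C)C(C)(C)O1)C/C=C(/Cl)CC(OC)OC | intermediate
20 | (3E,6R,7S,8R)-3-chloro-6-{[(1Z)-3-(Bpin)prop-1-en-1-yl]oxy}-7,8,9-tris(TBS-oxy)non-3-enal | CC(C)(C)[Si](C)(C)OC[C@@H](O[Si](C)(C)C(C)(C)C)[C@@H](O[Si](C)(C)C(C)(C)C)[C@H](O/C=C\CB1OC(C)(C)C(C)(C)O1)C/C=C(/Cl)CC=O | intermediate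
21 | O-Bpin borate ester of 22 | CC(C)(C)[Si](C)(C)OC[C@@H](O[Si](C)(C)C(C)(C)C)[C@@H](O[Si](C)(C)C(C)(C)C)[C@H]1C/C=C(/Cl)C[C@@H](OB2OC(C)(C)C(C)(C)O2)[C@@H](C=C)O1 | intermediate
22 | (2R,3R,5E,8R)-5-chloro-2-ethenyl-8-[(1S,2R)-1,2,3-tris(TBS-oxy)propyl]-3,4,7,8-tetrahydro-2H-oxocin-3-ol (3-OH cis to 2-vinyl; 2-H and 8-H cis) | CC(C)(C)[Si](C)(C)OC[C@@H](O[Si](C)(C)C(C)(C)C)[C@@H](O[Si](C)(C)C(C)(C)C)[C@H]1C/C=C(/Cl)C[C@@H](O)[C@@H](C=C)O1 | intermediate
23 | (2R,3R,5E,8R)-5-chloro-2-ethyl-8-[(1S,2R)-1,2,3-tris(TBS-oxy)propyl]-3,4,7,8-tetrahydro-2H-oxocin-3-ol | CC(C)(C)[Si](C)(C)OC[C@@H](O[Si](C)(C)C(C)(C)C)[C@@H](O[Si](C)(C)C(C)(C)C)[C@H]1C/C=C(/Cl)C[C@@H](O)[C@@H](CC)O1 | intermediate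
24 | (2R,3S,5E,8R)-3-bromo-5-chloro-2-ethyl-8-[(1S,2R)-1,2,3-tris(TBS-oxy)propyl]-3,4,7,8-tetrahydro-2H-oxocine | CC(C)(C)[Si](C)(C)OC[C@@H](O[Si](C)(C)C(C)(C)C)[C@@H](O[Si](C)(C)C(C)(C)C)[C@H]1C/C=C(/Cl)C[C@H](Br)[C@@H](CC)O1 | intermediate
25 | (2R,3S)-3-[(2R,4E,7S,8R)-7-bromo-5-chloro-8-ethyl-3,6,7,8-tetrahydro-2H-oxocin-2-yl]-2,3-bis(TBS-oxy)propan-1-ol | OC[C@@H](O[Si](C)(C)C(C)(C)C)[C@@H](O[Si](C)(C)C(C)(C)C)[C@H]1C/C=C(/Cl)C[C@H](Br)[C@@H](CC)O1 | intermediate
26 | (2S,3S)-3-[(2R,4E,7S,8R)-7-bromo-5-chloro-8-ethyl-3,6,7,8-tetrahydro-2H-oxocin-2-yl]-2,3-bis(TBS-oxy)propanal | O=C[C@@H](O[Si](C)(C)C(C)(C)C)[C@@H](O[Si](C)(C)C(C)(C)C)[C@H]1C/C=C(/Cl)C[C@H](Br)[C@@H](CC)O1 | intermediate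
27 | lithium β-silyl alkoxide from 26 and the lithiated bis-silylpropyne (diastereomer mixture at the two new centres) | CC(C)[Si](C(C)C)(C(C)C)C#CC([Si](C(C)C)(C(C)C)C(C)C)C(O[Li])[C@@H](O[Si](C)(C)C(C)(C)C)[C@@H](O[Si](C)(C)C(C)(C)C)[C@H]1C/C=C(/Cl)C[C@H](Br)[C@@H](CC)O1 | intermediate
28 | (2R,4E,7S,8R)-7-bromo-5-chloro-8-ethyl-2-[(1S,2R,3Z)-1,2-bis(TBS-oxy)-6-(triisopropylsilyl)hex-3-en-5-yn-1-yl]-3,6,7,8-tetrahydro-2H-oxocine | CC(C)[Si](C(C)C)(C(C)C)C#C/C=C\[C@@H](O[Si](C)(C)C(C)(C)C)[C@@H](O[Si](C)(C)C(C)(C)C)[C@H]1C/C=C(/Cl)C[C@H](Br)[C@@H](CC)O1 | intermediate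
29 | (1R,2R,3Z)-1-[(2R,4E,7S,8R)-7-bromo-5-chloro-8-ethyl-3,6,7,8-tetrahydro-2H-oxocin-2-yl]hex-3-en-5-yne-1,2-diol | C#C/C=C\[C@@H](O)[C@@H](O)[C@H]1C/C=C(/Cl)C[C@H](Br)[C@@H](CC)O1 | intermediate
30 | cyclic methyl orthoacetate of diol 29 (2-methoxy-2-methyl-1,3-dioxolane, epimers at the orthoester carbon) | C#C/C=C\[C@H]1OC(C)(OC)O[C@H]1[C@H]2C/C=C(/Cl)C[C@H](Br)[C@@H](CC)O2 | intermediate
31 | (1S,2S,3Z)-1-[(2R,4E,7S,8R)-7-bromo-5-chloro-8-ethyl-3,6,7,8-tetrahydro-2H-oxocin-2-yl]-2-chlorohex-3-en-5-yn-1-yl acetate | C#C/C=C\[C@H](Cl)[C@@H](OC(C)=O)[C@H]1C/C=C(/Cl)C[C@H](Br)[C@@H](CC)O1 | intermediate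
32 | (1S,2S,3Z)-1-[(2R,4E,7S,8R)-7-bromo-5-chloro-8-ethyl-3,6,7,8-tetrahydro-2H-oxocin-2-yl]-2-chlorohex-3-en-5-yn-1-ol, (3Z,5S,6S,7R,9E,12S,13R) in chain numbering | C#C/C=C\[C@H](Cl)[C@@H](O)[C@H]1C/C=C(/Cl)C[C@H](Br)[C@@H](CC)O1 | target

Total step count: 24
Longest linear sequence: 24 steps (from D-glucal)

**Steps most likely to fail**

Step 15. The double-bond migration may stop short, give E/Z mixtures or run on past the enol ether, or the nickel hydride may be consumed by insertion into the vinyl chloride. An (E)-boronate would carry through to the C12 epimer in step 16. The fallback sets out from 18 and makes the E isomer on purpose. Isomerisation with the cationic complex [Ir(cod)(PPh2Me)2]PF6 (activated with H2, THF, rt) should give the (E)-γ-alkoxyallylboronate F1. Cyclisation under the conditions of step 16, now through a chair with both the ring oxygen and the C11 chain equatorial, should give the trans-2-vinyl-3-hydroxy oxocene F2. Diimide reduction should give the ethyl compound F3, and Dess–Martin oxidation the C12 ketone F4. Reduction with LiBH(s-Bu)3 (THF, –78 °C), hydride entering anti to the C13 ethyl group, should give the cis alcohol, which is compound 23, where the route is rejoined.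

Step 16. The enol-ether-type allylboronate may be protonated and lose boron under the aqueous Lewis-acidic conditions, or intermolecular allylboration (oligomers) may outrun the medium-ring closure. The fallback sets out from 18 and reverses the order of unmasking and transposition. The acetal is hydrolysed first (PPTS, acetone/H2O) to the aldehyde F5, in which the alkenylboronate is inert towards the carbonyl group. Slow nickel-hydride isomerisation of F5 under anhydrous, highly dilute conditions then generates the reactive allylboronate only in low stationary concentration, next to its intramolecular acceptor (tandem olefin transposition/allylboration). The route is rejoined at the non-isolated aldehyde 20 and, after work-up, at 22.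

Step 23. The orthoester may hydrolyse to monoacetates instead of ionising, acetate may migrate, chloride may attack in part at C6 or in an SN2' sense at C3, and the later ester removal may close the chlorohydrin to an epoxide. The fallback sets out from diol 29 and avoids the ester altogether. SOCl2/Et3N (CH2Cl2, 0 °C) should give the cyclic sulfite F6. LiCl in DMF should open it by SN2 at the allylic C5 with inversion to the chloro sulfite half-ester F7, which loses SO2 on mildly acidic aqueous work-up and gives the target 32 directly.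

Further compounds
F1 | step 15 | (3E,6R,7S,8R)-3-chloro-1,1-dimethoxy-6-{[(1E)-3-(Bpin)prop-1-en-1-yl]oxy}-7,8,9-tris(TBS-oxy)non-3-ene | CC(C)(C)[Si](C)(C)OC[C@@H](O[Si](C)(C)C(C)(C)C)[C@@H](O[Si](C)(C)C(C)(C)C)[C@H](O/C=C/CB1OC(C)(C)C(C)(C)O1)C/C=C(/Cl)CC(OC)OC
F2 | step 15 | (2R,3S,5E,8R)-5-chloro-2-ethenyl-8-[(1S,2R)-1,2,3-tris(TBS-oxy)propyl]-3,4,7,8-tetrahydro-2H-oxocin-3-ol (C12 epimer of 22) | CC(C)(C)[Si](C)(C)OC[C@@H](O[Si](C)(C)C(C)(C)C)[C@@H](O[Si](C)(C)C(C)(C)C)[C@H]1C/C=C(/Cl)C[C@H](O)[C@@H](C=C)O1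
F3 | step 15 | (2R,3S,5E,8R)-5-chloro-2-ethyl-8-[(1S,2R)-1,2,3-tris(TBS-oxy)propyl]-3,4,7,8-tetrahydro-2H-oxocin-3-ol (C12 epimer of 23) | CC(C)(C)[Si](C)(C)OC[C@@H](O[Si](C)(C)C(C)(C)C)[C@@H](O[Si](C)(C)C(C)(C)C)[C@H]1C/C=C(/Cl)C[C@H](O)[C@@H](CC)O1
F4 | step 15 | C12 ketone: 5-chloro-2-ethyl-8-[(1S,2R)-1,2,3-tris(TBS-oxy)propyl]-7,8-dihydro-2H-oxocin-3(4H)-one, ring centres as in 23 | CC(C)(C)[Si](C)(C)OC[C@@H](O[Si](C)(C)C(C)(C)C)[C@@H](O[Si](C)(C)C(C)(C)C)[C@H]1C/C=C(/Cl)CC(=O)[C@@H](CC)O1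
F5 | step 16 | (3E,6R,7S,8R)-3-chloro-6-{[(2E)-3-(Bpin)prop-2-en-1-yl]oxy}-7,8,9-tris(TBS-oxy)non-3-enal | CC(C)(C)[Si](C)(C)OC[C@@H](O[Si](C)(C)C(C)(C)C)[C@@H](O[Si](C)(C)C(C)(C)C)[C@H](OC/C=C/B1OC(C)(C)C(C)(C)O1)C/C=C(/Cl)CC=O
F6 | step 23 | cyclic 5,6-sulfite of diol 29 (epimers at sulfur) | C#C/C=C\[C@H]1OS(=O)O[C@H]1[C@H]2C/C=C(/Cl)C[C@H](Br)[C@@H](CC)O2
F7 | step 23 | lithium salt of the 6-O-sulfite half-ester of the target | C#C/C=C\[C@H](Cl)[C@@H](OS(=O)[O-])[C@H]1C/C=C(/Cl)C[C@H](Br)[C@@H](CC)O1.[Li+]
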